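## Analysis of the target

The target is a C–C linked dimer of two 7-hydroxy-3-arylchromans (isoflavans). The upper chroman (O1, C2, C3, C4, C4a–C8a, benzo ring A) carries a 2-hydroxy-4-methoxyphenyl group (ring B) on C3 and a central arene (ring C) on C4. Ring C has a methoxyl ortho and a hydroxyl para to the bond to C4, and ortho to that hydroxyl it carries C3″ of the lower 7-hydroxychroman (benzo ring D). There are three stereocentres: C3 (S) and C4 (R) are adjacent and trans on the upper pyran ring, while C3″ (S) is insulated from them by ring C and has to be set on its own. Sensitive features are the four phenols on electron-rich rings, the doubly benzylic C4–H, and the C4–aryl bonds, which strong acid can ionise. The difficulty lies in the trans-3,4-diaryl pair under absolute control next to a remote third centre, and in keeping four hydroxyls and two methoxyls on four similar arenes apart. The strategy rests on ring A: it is a resorcinol unit with the ether oxygen O1 on C8a and the free hydroxyl on C7, meta to each other, C5, C6 and C8 unsubstituted, fused to the pyran through C4a–C8a. This is the pattern that a vinylketene and an alkynyl ether give on benzannulation, with the alkynyl ether oxygen becoming O1, so ring A and the pyran can be closed together from an acyclic chain that already holds C3 and C4.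

## Retrosynthetic reasoning

**37 to 36.** The last operation is hydrogenolysis of three benzyl ethers. Only three are needed, because the fourth phenol (C7–OH) is produced free by the ring-forming step. Benzyl is chosen because it withstands base, hydride, organolithium reagents, oxidants and light, and its removal is neutral and does not touch C4.

**36 to 31.** Ring A and the pyran are cut together along C4a–C8a, C7–C8, C6–C7 and C4a–C5. This leads to the acyclic α-diazo vinyl ketone 31, in which C7 is the carbonyl carbon, C4a the diazo carbon, C5/C6 the vinyl group and C8a/C8 an ethynyl ether on the C2 oxygen. Cutting here removes two rings and four bonds at once and leaves the C3/C4 pair on an open chain, where it can be set by catalyst control. The forward reaction has to turn 31 into a vinylketene and make it find the tethered ynol ether before anything else.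

**31 to 26.** The diazo group is introduced last (31 from enone 29), since it tolerates neither organolithium reagents nor hydrides. The enone comes from the allylic alcohol 28. The ynol ether of 28 comes from the dichlorovinyl ether 26 by a strongly basic elimination that no ketone would survive, so C7 stays at the alcohol level until after this step.

**26 to 21.** The C6–C7 bond is cut to aldehyde 25, a vinyl nucleophile being added in the forward sense. The C7 oxygen comes from anti-Markovnikov hydration of the terminal alkene of 22 (via 24). The C2 hydroxyl of 21 is converted to the dichlorovinyl ether before C7 is oxygenated, so the two oxygen termini never have to be told apart.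

**21 to 13 and 19.** The C3–C4 bond is cut. It is the only bond whose formation creates both stereocentres at once, and it divides the molecule into a cinnamyl half (13) and an arylacetic half (19). The forward reaction is an allylic substitution in which an iridium catalyst controls C4 and an isothiourea catalyst controls C3. The ester carbon becomes C2 and the vinyl group is the masked C4a–C7 unit. The labile α-aryl ester is reduced in the same flask.

**13 to 11.** The bond between ring C and the propenyl chain is cut to aryl bromide 11. The bromine is carried from starting material 1, which fixes the regiochemistry on ring C. The coupling is placed after the hydrogenation that sets C3″, because the cinnamyl alkene would not survive it.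

**11 to 4 and 6.** C3″ is set by asymmetric hydrogenation of the C3″=C4″ bond of isoflavene 10. Isoflavene 10 is unravelled through diol 9 to coumarin 8, and the C3″=C4″ bond of 8 is cut to nitrile 4 and salicylaldehyde 6. This uses condensation chemistry for the skeleton and one catalytic step for the stereocentre.

**4, 19 and 6 to 1, 14 and 5.** Both arylacetic units come from the salicylaldehydes 1 and 14 by benzylation and the same one-carbon homologation (via 2 and 15; 17 is hydrolysed to 18 and activated as 19). Aldehyde 6 comes from 5 by selective benzylation.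

## Alternatives that were turned down

**Alternative 1:** The disconnection removes C2 as a methylene unit (O1–C2 and C2–C3), leading back to the ring-contracted trans-2,3-diaryl-2,3-dihydrobenzofuran tetrapivalate A2. In the forward step a rhodium or copper methylene carbenoid from diazomethane A3 would add to the furan oxygen, and a [1,2] Stevens shift of the benzylic carbon would give the chroman tetrapivalate A1; four ester cleavages then follow.
- For: ring A is bought and not built, the trans-diaryl relationship would be settled in a rigid five-membered ring, and pivalates remove O–H and benzylic ether C–H competition. On the number of rings that must be constructed this plan is leaner than the chosen one.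
- Against: an aryl alkyl ether oxygen is a weak ylide donor, and A2 offers the least selective of all carbenoids five electron-rich arenes (cyclopropanation and ring expansion), a second chroman oxygen and two methoxyls. Oxonium-ylide [1,2] shifts run through radical pairs, so the migrating benzylic carbon, the later C3, can lose configuration. A3 is hazardous on scale.
- Comparison: the chosen key step uses a ketene and an ynol ether that are matched to each other and indifferent to arenes and ethers, and C3 and C4 are spectators in it. The price is a longer approach.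

**Alternative 2:** The disconnection cuts C3–C4 and O1–C2, so the pyran is assembled from an o-quinone methide (ring A, C4 and ring C) and an aldehyde. In the forward step the hydroxybenzhydrol A5 would release the quinone methide, the enamine of arylacetaldehyde A6 with a chiral secondary amine would add to it, and hemiacetalisation would give lactol A4. Reductive removal of the anomeric hydroxyl and hydrogenolysis complete the route.
- For: this is the most convergent plan and clearly shorter than the chosen one. A5 would come in one step from bromide 11 and aldehyde 6, and amine-catalysed quinone methide annulations with aldehydes are established. On step count and convergence it is stronger.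
- Against: arylacetaldehydes are poor partners (self-condensation, and an α-aryl centre that epimerises through the open hydroxy aldehyde). The quinone methide carries a very electron-rich aryl group and is therefore a weak electrophile, formed as an E/Z mixture, which undermines facial control at C4. The later lactol deoxygenation needs a Lewis acid and a silane, conditions under which the doubly benzylic C4–aryl bond can ionise.
- Comparison: the chosen route sets C3 and C4 by two independent catalysts on a substrate that is reduced at once to a non-epimerisable alcohol, and C4 never meets acid afterwards. It gives up brevity for that.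

**Alternative 3:** The disconnection takes ring C apart. In the forward step, photolysis of diazo enone A8, which carries the complete upper chroman on the diazo carbon and the lower chroman on the enone β-carbon, in the presence of methoxyacetylene A9 would give the tribenzyl ether A7 with the ring C hydroxyl free.
- For: this intermolecular benzannulation with an alkoxyacetylene is a known reaction type, so its precedent is better than that of the chosen key step. It joins two finished chroman halves, and it delivers the methoxyl and the hydroxyl of ring C already differentiated.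
- Against: it does not address the hardest problem. The trans-3,4-disubstituted upper chroman must still be made by other means, with an acylmethyl group on C4. In the ketone that precedes A8 the C3″ hydrogen is γ to the enone, so the base-mediated diazo transfer risks dienolate formation and loss of C3″. The ketene bears a bulky secondary substituent and must capture a volatile alkyne used in excess, in competition with dimerisation.
- Comparison: the chosen strategy builds ring A instead. Ketene and alkyne are in the same molecule, the same event closes the pyran, and the acyclic dyad is made by catalytic allylation. What it gives up is precedent for the ring-forming step.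

Key step: step 22

Remarks on the chemistry and conventions:
- Ar1 = 2-(benzyloxy)-4-methoxyphenyl.
- Ar2 = 4-(benzyloxy)-5-[(3S)-7-(benzyloxy)chroman-3-yl]-2-methoxyphenyl.
- Atom labels C2–C8a refer to the upper chroman of the target; C3″ is the stereocentre of the lower chroman.
- Assumption: the sense of induction of the chiral catalysts in steps 7 and 14 is not predicted here; the enantiomer of each ligand that leads to the stated configuration is meant.
- Compounds 1, 5, 14 and the reagents named on the reagent lines are taken to be commercial.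
- Compounds 28–31 are acid-, heat- and light-sensitive and should be handled cold, on base-washed silica, and used promptly.

## Route

Step 1
Reactants: 1 5-bromo-2-hydroxy-4-methoxybenzaldehyde
Product: 2 2-(benzyloxy)-5-bromo-4-methoxybenzaldehyde
Conditions: BnBr, K2CO3, DMF, 50 °C
Reagents that add atoms: benzyl bromide, BrCc1ccccc1
Why: Williamson ether synthesis on the only phenol; carbonate is sufficient for the formyl-activated phenol, and the aldehyde and aryl bromide are untouched.

Step 2
Reactants: 2 2-(benzyloxy)-5-bromo-4-methoxybenzaldehyde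
Product: 4 [2-(benzyloxy)-5-bromo-4-methoxyphenyl]acetonitrile, via N-(1-tosylvinyl)formamide 3 (not isolated)
Conditions: TosMIC, t-BuOK, DME, −40 °C; then MeOH, reflux
Reagents that add atoms: p-toluenesulfonylmethyl isocyanide (TosMIC), Cc1ccc(cc1)S(=O)(=O)C[N+]#[C-]
Why: van Leusen reductive cyanation: the TosMIC anion adds to the aldehyde, the oxazoline opens to formamide 3, and methanolysis with loss of sulfinate leaves the nitrile one carbon longer; the aryl bromide and the ethers are inert.

Step 3
Reactants: 5 2,4-dihydroxybenzaldehyde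
Product: 6 4-(benzyloxy)-2-hydroxybenzaldehyde
Conditions: BnBr (1.0 equiv), NaHCO3, KI (cat.), MeCN, 80 °C
Reagents that add atoms: benzyl bromide, BrCc1ccccc1
Why: Williamson ether synthesis under weak base; the 2-hydroxyl is held in a hydrogen bond to the formyl group and is the poorer nucleophile, so mono-alkylation should occur at O4.

Step 4
Reactants: 4 [2-(benzyloxy)-5-bromo-4-methoxyphenyl]acetonitrile; 6 4-(benzyloxy)-2-hydroxybenzaldehyde
Product: 8 7-(benzyloxy)-3-[2-(benzyloxy)-5-bromo-4-methoxyphenyl]-2H-chromen-2-one, via 2-iminochromene 7 (not isolated)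
Conditions: t-BuOK, DMF, 80 °C; then 2 M HCl, 60 °C
Reagents that add atoms: water, O
Why: Knoevenagel condensation of the benzylic nitrile with the aldehyde followed by addition of the phenoxide to the nitrile closes imino-lactone 7, and mild aqueous acid hydrolyses the imine; this standard 3-arylcoumarin synthesis forms the C3″–C4″ bond of the lower unit.

Step 5
Reactants: 8 7-(benzyloxy)-3-[2-(benzyloxy)-5-bromo-4-methoxyphenyl]-2H-chromen-2-one
Product: 9 (Z)-2-[2-(benzyloxy)-5-bromo-4-methoxyphenyl]-3-[4-(benzyloxy)-2-hydroxyphenyl]prop-2-en-1-ol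
Conditions: DIBAL-H (5 equiv), CH2Cl2, −78 → 0 °C; Rochelle salt work-up
Reagents that add atoms: none
Why: 1,2-Reduction of the unsaturated lactone through the lactol to the allylic diol; DIBAL-H leaves the aryl bromide and the alkene alone, and the Z geometry is inherited from the ring.

Step 6
Reactants: 9 (Z)-2-[2-(benzyloxy)-5-bromo-4-methoxyphenyl]-3-[4-(benzyloxy)-2-hydroxyphenyl]prop-2-en-1-ol
Product: 10 7-(benzyloxy)-3-[2-(benzyloxy)-5-bromo-4-methoxyphenyl]-2H-chromene
Conditions: PPh3, DIAD, THF, 0 °C → rt
Reagents that add atoms: none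
Why: Intramolecular Mitsunobu etherification; the Z alkene holds the phenol next to the activated primary allylic alcohol, so the six-membered 2H-chromene should close in preference to intermolecular reaction.

Step 7
Reactants: 10 7-(benzyloxy)-3-[2-(benzyloxy)-5-bromo-4-methoxyphenyl]-2H-chromene
Product: 11 (3S)-7-(benzyloxy)-3-[2-(benzyloxy)-5-bromo-4-methoxyphenyl]chromane
Conditions: H2 (50 bar), [Ir(cod)(chiral phosphine–oxazoline)]BArF (2 mol%), CH2Cl2, rt
Reagents that add atoms: none
Why: Iridium-catalysed asymmetric hydrogenation of a 3-aryl-2H-chromene, a known route to isoflavans; the chiral P,N ligand selects one face of the trisubstituted styrenic alkene and so sets C3″ as S, and the homogeneous catalyst cleaves neither benzyl ethers nor the aryl bromide.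

Step 8
Reactants: 11 (3S)-7-(benzyloxy)-3-[2-(benzyloxy)-5-bromo-4-methoxyphenyl]chromane
Product: 12 (E)-3-Ar2-prop-2-en-1-ol
Conditions: (E)-Bu3SnCH=CHCH2OH, Pd2(dba)3 (2 mol%), P(t-Bu)3 (8 mol%), CsF, dioxane, 90 °C
Reagents that add atoms: (E)-3-(tributylstannyl)prop-2-en-1-ol, CCCC[Sn](CCCC)(CCCC)/C=C/CO
Why: Stille cross-coupling of the electron-rich aryl bromide under fluoride activation with a bulky electron-rich phosphine; the alkene geometry is retained and the free allylic alcohol is tolerated.

Step 9
Reactants: 12 (E)-3-Ar2-prop-2-en-1-ol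
Product: 13 tert-butyl (E)-3-Ar2-prop-2-en-1-yl carbonate
Conditions: Boc2O, Bu4NHSO4 (cat.), 30% aq. NaOH, CH2Cl2, 0 °C → rt
Reagents that add atoms: di-tert-butyl dicarbonate, CC(C)(C)OC(=O)OC(=O)OC(C)(C)C
Why: O-Acylation of the primary allylic alcohol under phase-transfer conditions gives the tert-butyl carbonate, the leaving group for the iridium-catalysed allylic substitution; the tert-butoxide it releases later is a poor nucleophile toward an active ester.

Step 10
Reactants: 14 2-hydroxy-4-methoxybenzaldehyde
Product: 15 2-(benzyloxy)-4-methoxybenzaldehyde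
Conditions: BnBr, K2CO3, DMF, 50 °C
Reagents that add atoms: benzyl bromide, BrCc1ccccc1
Why: Williamson ether synthesis on the only phenol, as in step 1.

Step 11
Reactants: 15 2-(benzyloxy)-4-methoxybenzaldehyde
Product: 17 [2-(benzyloxy)-4-methoxyphenyl]acetonitrile, via N-(1-tosylvinyl)formamide 16 (not isolated)
Conditions: TosMIC, t-BuOK, DME, −40 °C; then MeOH, reflux
Reagents that add atoms: p-toluenesulfonylmethyl isocyanide (TosMIC), Cc1ccc(cc1)S(=O)(=O)C[N+]#[C-]
Why: van Leusen reductive cyanation, the same one-carbon homologation as in step 2.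

Step 12
Reactants: 17 [2-(benzyloxy)-4-methoxyphenyl]acetonitrile
Product: 18 [2-(benzyloxy)-4-methoxyphenyl]acetic acid
Conditions: KOH, EtOH/H2O, reflux; then aq. HCl
Reagents that add atoms: water, O; potassium hydroxide, [K+].[OH-]
Why: Alkaline nitrile hydrolysis through the amide; benzyl and methyl aryl ethers are stable to hot aqueous base.

Step 13
Reactants: 18 [2-(benzyloxy)-4-methoxyphenyl]acetic acid
Product: 19 pentafluorophenyl [2-(benzyloxy)-4-methoxyphenyl]acetate
Conditions: C6F5OH, EDC·HCl, DMAP (cat.), CH2Cl2, 0 °C → rt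
Reagents that add atoms: pentafluorophenol, Oc1c(F)c(F)c(F)c(F)c1F
Why: Carbodiimide (Steglich-type) esterification gives the active ester whose aryloxide later turns the isothiourea catalyst over.

Step 14
Reactants: 13 tert-butyl (E)-3-Ar2-prop-2-en-1-yl carbonate; 19 pentafluorophenyl [2-(benzyloxy)-4-methoxyphenyl]acetate
Product: 21 (2S,3S)-2-Ar1-3-Ar2-pent-4-en-1-ol, via allylated pentafluorophenyl ester 20 (not isolated)
Conditions: cyclometalated Ir–phosphoramidite complex (4 mol%), benzotetramisole (10 mol%), THF, rt; then LiBH4, 0 °C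
Reagents that add atoms: none
Why: Stereodivergent allylic substitution of an aryl acetic ester by synergistic iridium and isothiourea catalysis: the iridium complex ionises 13 and fixes C4 at the aryl-bearing allyl terminus (branched attack), the catalyst-bound C1-ammonium enolate of 19 presents one face and fixes C3, and pentafluorophenoxide releases the Lewis base. Each centre answers to its own catalyst, so the syn (2S,3S) isomer is addressed by the choice of both enantiomers and the remote C3″ has no say. Reduction of the labile active ester 20 in the same flask locks C3 as the alcohol.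

Step 15
Reactants: 21 (2S,3S)-2-Ar1-3-Ar2-pent-4-en-1-ol
Product: 22 (2S,3S)-1-{[(E)-1,2-dichloroethenyl]oxy}-2-Ar1-3-Ar2-pent-4-ene
Conditions: KH (2.2 equiv), THF, 0 °C; Cl2C=CHCl, −50 °C → rt
Reagents that add atoms: trichloroethylene, ClC=C(Cl)Cl
Why: Addition of the potassium alkoxide to dichloroacetylene generated in situ from trichloroethylene gives the (E)-1,2-dichlorovinyl ether, a base-stable masked alkynyl ether; it also keeps O1 distinct from the oxygen still to come at C7.

Step 16
Reactants: 22 (2S,3S)-1-{[(E)-1,2-dichloroethenyl]oxy}-2-Ar1-3-Ar2-pent-4-ene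
Product: 24 (3S,4S)-4-Ar1-3-Ar2-5-{[(E)-1,2-dichloroethenyl]oxy}pentan-1-ol, via B-alkyl-9-BBN 23 (not isolated)
Conditions: 9-BBN, THF, 0 °C → rt; then H2O2, aq. NaOH, 0 °C
Reagents that add atoms: hydrogen peroxide, OO
Why: Anti-Markovnikov hydroboration–oxidation; 9-BBN should select the monosubstituted alkene over the chlorinated, trisubstituted enol ether and places boron, then oxygen, on the terminal carbon, the later C7.

Step 17
Reactants: 24 (3S,4S)-4-Ar1-3-Ar2-5-{[(E)-1,2-dichloroethenyl]oxy}pentan-1-ol
Product: 25 (3S,4S)-4-Ar1-3-Ar2-5-{[(E)-1,2-dichloroethenyl]oxy}pentanal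
Conditions: Dess–Martin periodinane, NaHCO3, CH2Cl2, 0 °C → rt
Reagents that add atoms: none
Why: Dess–Martin oxidation of the primary alcohol under buffered conditions; the α-carbon is a methylene group, so no stereocentre is at risk.

Step 18
Reactants: 25 (3S,4S)-4-Ar1-3-Ar2-5-{[(E)-1,2-dichloroethenyl]oxy}pentanal
Product: 26 (3RS,5S,6S)-6-Ar1-5-Ar2-7-{[(E)-1,2-dichloroethenyl]oxy}hept-1-en-3-ol
Conditions: CH2=CHMgBr, THF, −78 °C; aq. NH4Cl
Reagents that add atoms: vinylmagnesium bromide, C=C[Mg]Br
Why: Grignard 1,2-addition brings in C5 and C6 as the vinyl group; the new carbinol centre forms without control and is removed by oxidation in step 20.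

Step 19
Reactants: 26 (3RS,5S,6S)-6-Ar1-5-Ar2-7-{[(E)-1,2-dichloroethenyl]oxy}hept-1-en-3-ol
Product: 28 (3RS,5S,6S)-6-Ar1-5-Ar2-7-(ethynyloxy)hept-1-en-3-ol, via dilithiated alkynyl ether 27 (not isolated)
Conditions: n-BuLi (3.5 equiv), THF, −78 → −40 °C; then MeOH, −78 °C
Reagents that add atoms: none
Why: Excess n-butyllithium converts the dichlorovinyl ether by β-elimination and chlorine–lithium exchange into the lithium alkynyl ether 27, the carbinol being protected as its lithium alkoxide, and methanol protonates it to the terminal ynol ether; the step is placed before ketone formation because no carbonyl group would survive the reagent.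

Step 20
Reactants: 28 (3RS,5S,6S)-6-Ar1-5-Ar2-7-(ethynyloxy)hept-1-en-3-ol
Product: 29 (5S,6S)-6-Ar1-5-Ar2-7-(ethynyloxy)hept-1-en-3-one
Conditions: Dess–Martin periodinane, NaHCO3, CH2Cl2, 0 °C
Reagents that add atoms: none
Why: Dess–Martin oxidation of the secondary allylic alcohol to the vinyl ketone; the bicarbonate buffer and low temperature should spare the acid-sensitive ynol ether and the Michael-prone enone.

Step 21
Reactants: 29 (5S,6S)-6-Ar1-5-Ar2-7-(ethynyloxy)hept-1-en-3-one
Product: 31 (5S,6S)-4-diazo-6-Ar1-5-Ar2-7-(ethynyloxy)hept-1-en-3-one, via trifluoroacetyl ketone 30 (not isolated)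
Conditions: LiHMDS, THF, −78 °C; CF3CO2CH2CF3, −78 °C; aq. NH4Cl; then MsN3, Et3N, H2O (1 equiv), MeCN, rt
Reagents that add atoms: methanesulfonyl azide, CS(=O)(=O)N=[N+]=[N-]
Why: Detrifluoroacetylative diazo transfer (a Regitz-type deacylative diazo transfer): kinetic enolate formation at the only enolisable position (C4a), C-trifluoroacetylation to 30, then reaction with the sulfonyl azide with loss of the trifluoroacetyl group; this is the established method for α′-diazo-α,β-unsaturated ketones, and neither C3 nor C4 is acidic under the conditions.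

Step 22
Reactants: 31 (5S,6S)-4-diazo-6-Ar1-5-Ar2-7-(ethynyloxy)hept-1-en-3-one
Product: 36 (3S,4R)-3-Ar1-4-Ar2-chroman-7-ol, via vinylketene 32 (not isolated), via fused alkoxycyclobutenone 33 (not isolated), via dienylketene 34 (not isolated), via cyclohexadienone 35 (not isolated)
Conditions: hν (350 nm, Pyrex), degassed ClCH2CH2Cl, 0.002 M, rt; then 80 °C
Reagents that add atoms: none
Why: Proposed new method: irradiation expels nitrogen from the diazo ketone and the vinyl group migrates from C7 to C4a (photochemical Wolff rearrangement, forming C4a–C5) to give vinylketene 32; the ethynyl ether then adds across the ketene C=C in an intramolecular [2+2] cycloaddition, C7 bonding to the terminal alkyne carbon C8 and C4a to the oxygen-bearing carbon C8a, to give alkoxycyclobutenone 33. The closest known chemistry is the photochemical (second-generation) Danheiser benzannulation of α-diazo enones with alkynyl ethers, which is intermolecular, together with intramolecular ketene–alkene and ketene–alkyne [2+2] cycloadditions through short carbon tethers; the union of the two through an O–CH2 tether has not been shown. The pyran closes in the [2+2] event as a six-membered ring through the C4a–C4–C3–C2–O1–C8a tether (fused bicyclo[4.2.0] mode). Ring A closes afterwards: 4π-electrocyclic opening of 33 gives dienylketene 34, in which the C8a=C4a bond lies inside the new pyran and so holds the ketene and vinyl termini cis, and 6π-electrocyclisation (C6–C7) followed by tautomerisation of dienone 35 gives the phenol. No stereocentre is created in the product; the quaternary C4a of 33 is transient, and C3, C4 and C3″ are spectators that never sit next to a carbonyl or a cation. The step needs the [2+2] regiochemistry and intramolecular capture of the ketene: the polarity of the ynol ether (nucleophilic terminal carbon, cation-stabilising O-bearing carbon) and the tether length call for the same bond pairing, and high dilution holds back ketene dimerisation and acylation of the product phenol by 32. The main competing channel, a 1,2-shift of the C4 hydrogen to the carbene carbon, is less likely under direct excitation, where rearrangement is concerted from the s-Z conformer, than under metal catalysis.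

Step 23
Reactants: 36 (3S,4R)-3-Ar1-4-Ar2-chroman-7-ol
Product: 37 (3S,4R)-4-{4-hydroxy-5-[(3S)-7-hydroxychroman-3-yl]-2-methoxyphenyl}-3-(2-hydroxy-4-methoxyphenyl)chroman-7-ol
Conditions: H2 (1 atm), 10% Pd/C, EtOAc/MeOH, rt
Reagents that add atoms: none
Why: Hydrogenolysis of the three benzyl ethers over palladium; the C4–aryl bonds, the chroman C–O bonds and all three stereocentres are inert under these neutral conditions, and the product is the target.

## Compound list

1 | 5-bromo-2-hydroxy-4-methoxybenzaldehyde | COc1cc(O)c(C=O)cc1Br | starting material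
2 | 2-(benzyloxy)-5-bromo-4-methoxybenzaldehyde | COc1cc(OCc2ccccc2)c(C=O)cc1Br | intermediate
3 | N-{2-[2-(benzyloxy)-5-bromo-4-methoxyphenyl]-1-tosylethenyl}formamide | O=CNC(=Cc1cc(Br)c(OC)cc1OCc1ccccc1)S(=O)(=O)c1ccc(C)cc1 | intermediate (not isolated)
4 | [2-(benzyloxy)-5-bromo-4-methoxyphenyl]acetonitrile | N#CCc1cc(Br)c(OC)cc1OCc1ccccc1 | intermediate
5 | 2,4-dihydroxybenzaldehyde | O=Cc1ccc(O)cc1O | starting material
6 | 4-(benzyloxy)-2-hydroxybenzaldehyde | O=Cc1ccc(OCc2ccccc2)cc1O | intermediate
7 | 7-(benzyloxy)-3-[2-(benzyloxy)-5-bromo-4-methoxyphenyl]-2H-chromen-2-imine | N=C1Oc2cc(OCc3ccccc3)ccc2C=C1c1cc(Br)c(OC)cc1OCc1ccccc1 | intermediate (not isolated)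
8 | 7-(benzyloxy)-3-[2-(benzyloxy)-5-bromo-4-methoxyphenyl]-2H-chromen-2-one | O=C1Oc2cc(OCc3ccccc3)ccc2C=C1c1cc(Br)c(OC)cc1OCc1ccccc1 | intermediate
9 | (Z)-2-[2-(benzyloxy)-5-bromo-4-methoxyphenyl]-3-[4-(benzyloxy)-2-hydroxyphenyl]prop-2-en-1-ol | OC/C(=C\c1ccc(OCc2ccccc2)cc1O)c1cc(Br)c(OC)cc1OCc1ccccc1 | intermediate
10 | 7-(benzyloxy)-3-[2-(benzyloxy)-5-bromo-4-methoxyphenyl]-2H-chromene | COc1cc(OCc2ccccc2)c(cc1Br)C1=Cc2ccc(OCc3ccccc3)cc2OC1 | intermediate
11 | (3S)-7-(benzyloxy)-3-[2-(benzyloxy)-5-bromo-4-methoxyphenyl]chromane | COc1cc(OCc2ccccc2)c(cc1Br)[C@H]1COc2cc(OCc3ccccc3)ccc2C1 | intermediate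
12 | (E)-3-{4-(benzyloxy)-5-[(3S)-7-(benzyloxy)chroman-3-yl]-2-methoxyphenyl}prop-2-en-1-ol | COc1cc(OCc2ccccc2)c(cc1/C=C/CO)[C@H]1COc2cc(OCc3ccccc3)ccc2C1 | intermediate
13 | tert-butyl (E)-3-{4-(benzyloxy)-5-[(3S)-7-(benzyloxy)chroman-3-yl]-2-methoxyphenyl}prop-2-en-1-yl carbonate | COc1cc(OCc2ccccc2)c(cc1/C=C/COC(=O)OC(C)(C)C)[C@H]1COc2cc(OCc3ccccc3)ccc2C1 | intermediate
14 | 2-hydroxy-4-methoxybenzaldehyde | COc1ccc(C=O)c(O)c1 | starting material
15 | 2-(benzyloxy)-4-methoxybenzaldehyde | COc1ccc(C=O)c(OCc2ccccc2)c1 | intermediate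
16 | N-{2-[2-(benzyloxy)-4-methoxyphenyl]-1-tosylethenyl}formamide | O=CNC(=Cc1ccc(OC)cc1OCc1ccccc1)S(=O)(=O)c1ccc(C)cc1 | intermediate (not isolated)
17 | [2-(benzyloxy)-4-methoxyphenyl]acetonitrile | N#CCc1ccc(OC)cc1OCc1ccccc1 | intermediate
18 | [2-(benzyloxy)-4-methoxyphenyl]acetic acid | OC(=O)Cc1ccc(OC)cc1OCc1ccccc1 | intermediate
19 | pentafluorophenyl [2-(benzyloxy)-4-methoxyphenyl]acetate | O=C(Cc1ccc(OC)cc1OCc1ccccc1)Oc1c(F)c(F)c(F)c(F)c1F | intermediate
20 | pentafluorophenyl (2S,3S)-2-Ar1-3-Ar2-pent-4-enoate | COc1ccc([C@H]([C@@H](c2cc([C@H]3COc4cc(OCc5ccccc5)ccc4C3)c(OCc3ccccc3)cc2OC)C=C)C(=O)Oc2c(F)c(F)c(F)c(F)c2F)c(OCc2ccccc2)c1 | intermediate (not isolated)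
21 | (2S,3S)-2-Ar1-3-Ar2-pent-4-en-1-ol | COc1ccc([C@H]([C@@H](c2cc([C@H]3COc4cc(OCc5ccccc5)ccc4C3)c(OCc3ccccc3)cc2OC)C=C)CO)c(OCc2ccccc2)c1 | intermediate
22 | (2S,3S)-1-{[(E)-1,2-dichloroethenyl]oxy}-2-Ar1-3-Ar2-pent-4-ene | COc1ccc([C@H]([C@@H](c2cc([C@H]3COc4cc(OCc5ccccc5)ccc4C3)c(OCc3ccccc3)cc2OC)C=C)CO/C(Cl)=C\Cl)c(OCc2ccccc2)c1 | intermediate
23 | 9-[(3S,4S)-4-Ar1-3-Ar2-5-{[(E)-1,2-dichloroethenyl]oxy}pentyl]-9-borabicyclo[3.3.1]nonane | COc1ccc([C@H]([C@@H](c2cc([C@H]3COc4cc(OCc5ccccc5)ccc4C3)c(OCc3ccccc3)cc2OC)CCB2C3CCCC2CCC3)CO/C(Cl)=C\Cl)c(OCc2ccccc2)c1 | intermediate (not isolated)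
24 | (3S,4S)-4-Ar1-3-Ar2-5-{[(E)-1,2-dichloroethenyl]oxy}pentan-1-ol | COc1ccc([C@H]([C@@H](c2cc([C@H]3COc4cc(OCc5ccccc5)ccc4C3)c(OCc3ccccc3)cc2OC)CCO)CO/C(Cl)=C\Cl)c(OCc2ccccc2)c1 | intermediate
25 | (3S,4S)-4-Ar1-3-Ar2-5-{[(E)-1,2-dichloroethenyl]oxy}pentanal | COc1ccc([C@H]([C@@H](c2cc([C@H]3COc4cc(OCc5ccccc5)ccc4C3)c(OCc3ccccc3)cc2OC)CC=O)CO/C(Cl)=C\Cl)c(OCc2ccccc2)c1 | intermediate
26 | (3RS,5S,6S)-6-Ar1-5-Ar2-7-{[(E)-1,2-dichloroethenyl]oxy}hept-1-en-3-ol | COc1ccc([C@H]([C@@H](c2cc([C@H]3COc4cc(OCc5ccccc5)ccc4C3)c(OCc3ccccc3)cc2OC)CC(O)C=C)CO/C(Cl)=C\Cl)c(OCc2ccccc2)c1 | intermediate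
27 | lithium alkoxide and lithium acetylide of 28 (dilithiated alkynyl ether) | COc1ccc([C@H]([C@@H](c2cc([C@H]3COc4cc(OCc5ccccc5)ccc4C3)c(OCc3ccccc3)cc2OC)CC(O[Li])C=C)COC#C[Li])c(OCc2ccccc2)c1 | intermediate (not isolated)
28 | (3RS,5S,6S)-6-Ar1-5-Ar2-7-(ethynyloxy)hept-1-en-3-ol | COc1ccc([C@H]([C@@H](c2cc([C@H]3COc4cc(OCc5ccccc5)ccc4C3)c(OCc3ccccc3)cc2OC)CC(O)C=C)COC#C)c(OCc2ccccc2)c1 | intermediate
29 | (5S,6S)-6-Ar1-5-Ar2-7-(ethynyloxy)hept-1-en-3-one | COc1ccc([C@H]([C@@H](c2cc([C@H]3COc4cc(OCc5ccccc5)ccc4C3)c(OCc3ccccc3)cc2OC)CC(=O)C=C)COC#C)c(OCc2ccccc2)c1 | intermediate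
30 | 4-(trifluoroacetyl) derivative of 29 (β-diketone, largely enolised; C5 and C6 as in 29) | COc1ccc([C@H]([C@@H](c2cc([C@H]3COc4cc(OCc5ccccc5)ccc4C3)c(OCc3ccccc3)cc2OC)C(C(=O)C=C)C(=O)C(F)(F)F)COC#C)c(OCc2ccccc2)c1 | intermediate (not isolated)
31 | (5S,6S)-4-diazo-6-Ar1-5-Ar2-7-(ethynyloxy)hept-1-en-3-one | COc1ccc([C@H]([C@@H](c2cc([C@H]3COc4cc(OCc5ccccc5)ccc4C3)c(OCc3ccccc3)cc2OC)C(=[N+]=[N-])C(=O)C=C)COC#C)c(OCc2ccccc2)c1 | intermediate (key-step precursor)
32 | vinylketene from 31: 4-Ar1-3-Ar2-2-ethenyl-5-(ethynyloxy)pent-1-en-1-one (stereocentres as in 31) | COc1ccc([C@H]([C@@H](c2cc([C@H]3COc4cc(OCc5ccccc5)ccc4C3)c(OCc3ccccc3)cc2OC)C(C=C)=C=O)COC#C)c(OCc2ccccc2)c1 | intermediate (not isolated)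
33 | fused alkoxycyclobutenone: 4-Ar1-5-Ar2-6-ethenyl-2-oxabicyclo[4.2.0]oct-1(8)-en-7-one (C3 and C4 of the target fixed, ring-fusion carbon either way) | COc1ccc([C@H]2COC3=CC(=O)C3(C=C)[C@@H]2c2cc([C@H]3COc4cc(OCc5ccccc5)ccc4C3)c(OCc3ccccc3)cc2OC)c(OCc2ccccc2)c1 | intermediate (not isolated)
34 | dienylketene: 3-Ar1-4-Ar2-5-ethenyl-6-(2-oxoethenyl)-3,4-dihydro-2H-pyran | COc1ccc([C@H]2COC(C=C=O)=C(C=C)[C@@H]2c2cc([C@H]3COc4cc(OCc5ccccc5)ccc4C3)c(OCc3ccccc3)cc2OC)c(OCc2ccccc2)c1 | intermediate (not isolated)
35 | cyclohexadienone tautomer of 36: 3-Ar1-4-Ar2-3,4-dihydro-2H-chromen-7(6H)-one | COc1ccc([C@H]2COC3=CC(=O)CC=C3[C@@H]2c2cc([C@H]3COc4cc(OCc5ccccc5)ccc4C3)c(OCc3ccccc3)cc2OC)c(OCc2ccccc2)c1 | intermediate (not isolated)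
36 | (3S,4R)-3-[2-(benzyloxy)-4-methoxyphenyl]-4-{4-(benzyloxy)-5-[(3S)-7-(benzyloxy)chroman-3-yl]-2-methoxyphenyl}chroman-7-ol | COc1ccc([C@H]2COc3cc(O)ccc3[C@@H]2c2cc([C@H]3COc4cc(OCc5ccccc5)ccc4C3)c(OCc3ccccc3)cc2OC)c(OCc2ccccc2)c1 | intermediate (key-step product)
37 | (3S,4R)-4-{4-hydroxy-5-[(3S)-7-hydroxychroman-3-yl]-2-methoxyphenyl}-3-(2-hydroxy-4-methoxyphenyl)chroman-7-ol | COc1ccc([C@H]2COc3cc(O)ccc3[C@@H]2c2cc([C@H]3COc4cc(O)ccc4C3)c(O)cc2OC)c(O)c1 | target

## Step count and risks

Total: 23 steps. Longest linear sequence: 18 steps (1, 2, 4–9, 14–23). Step 3 and steps 10–13 are side branches that join at steps 4 and 14.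

**Step 22 (key step).**
- What may go wrong: the ketene may fail to reach the tethered ynol ether in the required geometry, so that dimerisation, acylation of the product phenol, or a 1,2-hydrogen shift from C4 to the carbene centre take over. The diazo group may also add thermally to the ynol ether before irradiation (dipolar cycloaddition on storage).
- Fallback with known chemistry, from 29 back to 36: the ynol ether of 29 is hydrated with a trace of acid in wet THF to the keto acetate F1. The same diazo transfer gives the diazo ketone acetate F2. Irradiation of F2 with (triisopropylsilyloxy)acetylene in an intermolecular photochemical Danheiser benzannulation gives the resorcinol monosilyl ether F3, with the free hydroxyl at C7 and the silyloxy group at C8a. Methanolysis of the acetate and fluoride cleavage of the silyl ether give the triol F4. A Mitsunobu etherification, in which only the C8a hydroxyl can reach C2, closes the pyran and returns to 36.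

**Step 21.**
- What may go wrong: Michael addition of the lithium enolate to the unsubstituted vinyl ketone (oligomerisation), or competing deprotonation and acylation at the ynol ether terminus.
- Fallback, from 25 back to 36: the vinyl group is replaced by a β-silylvinyl group, a much weaker Michael acceptor. Addition of (E)-2-(trimethylsilyl)vinyllithium to 25 gives the silyl allylic alcohol F5. n-Butyllithium then methanol gives the ynol ether F6. Dess–Martin oxidation gives the β-silyl enone F7, and diazo transfer the diazo ketone F8. Photolysis under the conditions of step 22 gives the 6-silyl chromanol F9, and ipso-protodesilylation ortho to the phenol with trifluoroacetic acid at 0 °C returns to 36.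

**Step 14.**
- What may go wrong: erosion of branched selectivity or of facial control by the ortho substituents on both partners, or epimerisation of the active ester at C3 before reduction.
- Fallback, from 12 and 18 back to 21: esterification gives the cinnamyl arylacetate F10. An Ireland–Claisen rearrangement through its chair transition state gives the syn acid F11; the absolute sense is supplied by a chiral boron ketene acetal or, failing that, by separation of the two syn diastereomers, which differ because of C3″. Hydride reduction of F11 gives 21.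

**Step 7.**
- What may go wrong: low conversion or low facial selectivity, because the ortho-benzyloxy group twists the 3-aryl ring out of the alkene plane; air oxidation of the isoflavene 10.
- Fallback, from 9 back to 11: hydroxyl-directed asymmetric hydrogenation of the allylic alcohol 9 with a ruthenium–BINAP catalyst gives the saturated diol F12 before ring closure, and the Mitsunobu etherification of step 6 then gives 11.

Further compounds

F1 | step 22 | (2S,3S)-2-Ar1-3-Ar2-5-oxohept-6-en-1-yl acetate (keto acetate from 29) | COc1ccc([C@H]([C@@H](c2cc([C@H]3COc4cc(OCc5ccccc5)ccc4C3)c(OCc3ccccc3)cc2OC)CC(=O)C=C)COC(C)=O)c(OCc2ccccc2)c1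
F2 | step 22 | (2S,3S)-4-diazo-2-Ar1-3-Ar2-5-oxohept-6-en-1-yl acetate | COc1ccc([C@H]([C@@H](c2cc([C@H]3COc4cc(OCc5ccccc5)ccc4C3)c(OCc3ccccc3)cc2OC)C(=[N+]=[N-])C(=O)C=C)COC(C)=O)c(OCc2ccccc2)c1
F3 | step 22 | 2-Ar1-3-Ar2-3-[4-hydroxy-2-(triisopropylsilyloxy)phenyl]propyl acetate (C3 and C4 of the target fixed) | COc1ccc([C@H]([C@@H](c2cc([C@H]3COc4cc(OCc5ccccc5)ccc4C3)c(OCc3ccccc3)cc2OC)c2ccc(O)cc2O[Si](C(C)C)(C(C)C)C(C)C)COC(C)=O)c(OCc2ccccc2)c1
F4 | step 22 | 4-[1-Ar2-2-Ar1-3-hydroxypropyl]benzene-1,3-diol (C3 and C4 of the target fixed) | COc1ccc([C@H]([C@@H](c2cc([C@H]3COc4cc(OCc5ccccc5)ccc4C3)c(OCc3ccccc3)cc2OC)c2ccc(O)cc2O)CO)c(OCc2ccccc2)c1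
F5 | step 21 | (1E,5S,6S)-6-Ar1-5-Ar2-7-{[(E)-1,2-dichloroethenyl]oxy}-1-(trimethylsilyl)hept-1-en-3-ol (carbinol epimers) | COc1ccc([C@H]([C@@H](c2cc([C@H]3COc4cc(OCc5ccccc5)ccc4C3)c(OCc3ccccc3)cc2OC)CC(O)/C=C/[Si](C)(C)C)CO/C(Cl)=C\Cl)c(OCc2ccccc2)c1
F6 | step 21 | (1E,5S,6S)-6-Ar1-5-Ar2-7-(ethynyloxy)-1-(trimethylsilyl)hept-1-en-3-ol (carbinol epimers) | COc1ccc([C@H]([C@@H](c2cc([C@H]3COc4cc(OCc5ccccc5)ccc4C3)c(OCc3ccccc3)cc2OC)CC(O)/C=C/[Si](C)(C)C)COC#C)c(OCc2ccccc2)c1
F7 | step 21 | (1E,5S,6S)-6-Ar1-5-Ar2-7-(ethynyloxy)-1-(trimethylsilyl)hept-1-en-3-one | COc1ccc([C@H]([C@@H](c2cc([C@H]3COc4cc(OCc5ccccc5)ccc4C3)c(OCc3ccccc3)cc2OC)CC(=O)/C=C/[Si](C)(C)C)COC#C)c(OCc2ccccc2)c1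
F8 | step 21 | (1E,5S,6S)-4-diazo-6-Ar1-5-Ar2-7-(ethynyloxy)-1-(trimethylsilyl)hept-1-en-3-one | COc1ccc([C@H]([C@@H](c2cc([C@H]3COc4cc(OCc5ccccc5)ccc4C3)c(OCc3ccccc3)cc2OC)C(=[N+]=[N-])C(=O)/C=C/[Si](C)(C)C)COC#C)c(OCc2ccccc2)c1
F9 | step 21 | (3S,4S)-3-Ar1-4-Ar2-6-(trimethylsilyl)chroman-7-ol | COc1ccc([C@H]2COc3cc(O)c([Si](C)(C)C)cc3[C@@H]2c2cc([C@H]3COc4cc(OCc5ccccc5)ccc4C3)c(OCc3ccccc3)cc2OC)c(OCc2ccccc2)c1
F10 | step 14 | (E)-3-Ar2-prop-2-en-1-yl [2-(benzyloxy)-4-methoxyphenyl]acetate | COc1cc(OCc2ccccc2)c(cc1/C=C/COC(=O)Cc1ccc(OC)cc1OCc1ccccc1)[C@H]1COc2cc(OCc3ccccc3)ccc2C1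
F11 | step 14 | (2S,3S)-2-Ar1-3-Ar2-pent-4-enoic acid | COc1ccc([C@H]([C@@H](c2cc([C@H]3COc4cc(OCc5ccccc5)ccc4C3)c(OCc3ccccc3)cc2OC)C=C)C(O)=O)c(OCc2ccccc2)c1
F12 | step 7 | (2S)-2-[2-(benzyloxy)-5-bromo-4-methoxyphenyl]-3-[4-(benzyloxy)-2-hydroxyphenyl]propan-1-ol | COc1cc(OCc2ccccc2)c(cc1Br)[C@H](Cc1ccc(OCc2ccccc2)cc1O)CO
A1 | alternative 1 | tetra-O-pivaloyl derivative of the target | COc1ccc([C@H]2COc3cc(OC(=O)C(C)(C)C)ccc3[C@@H]2c2cc([C@H]5COc6cc(OC(=O)C(C)(C)C)ccc6C5)c(OC(=O)C(C)(C)C)cc2OC)c(OC(=O)C(C)(C)C)c1
A2 | alternative 1 | (2S,3R)-trans-2,3-diaryl-2,3-dihydrobenzofuran tetrapivalate (ring-contracted precursor of A1) | COc1ccc([C@H]2Oc3cc(OC(=O)C(C)(C)C)ccc3[C@@H]2c2cc([C@H]5COc6cc(OC(=O)C(C)(C)C)ccc6C5)c(OC(=O)C(C)(C)C)cc2OC)c(OC(=O)C(C)(C)C)c1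
A3 | alternative 1 | diazomethane | C=[N+]=[N-]
A4 | alternative 2 | trans-3,4-diarylchroman-2-ol, tetrabenzyl ether (anomeric mixture at C2) | COc1ccc([C@H]2C(O)Oc3cc(OCc4ccccc4)ccc3[C@@H]2c2cc([C@H]5COc6cc(OCc7ccccc7)ccc6C5)c(OCc5ccccc5)cc2OC)c(OCc2ccccc2)c1
A5 | alternative 2 | 5-(benzyloxy)-2-[Ar2(hydroxy)methyl]phenol (hydroxybenzhydrol, carbinol centre of either configuration) | OC(c1ccc(OCc2ccccc2)cc1O)c1cc([C@H]2COc3cc(OCc4ccccc4)ccc3C2)c(OCc2ccccc2)cc1OC
A6 | alternative 2 | [2-(benzyloxy)-4-methoxyphenyl]acetaldehyde | O=CCc1ccc(OC)cc1OCc1ccccc1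
A7 | alternative 3 | tri-O-benzyl target with the ring C hydroxyl free | COc1ccc([C@H]2COc3cc(OCc4ccccc4)ccc3[C@@H]2c2cc([C@H]5COc6cc(OCc7ccccc7)ccc6C5)c(O)cc2OC)c(OCc2ccccc2)c1
A8 | alternative 3 | (E)-1-diazo-1-[(3S,4R)-3-Ar1-7-(benzyloxy)chroman-4-yl]-4-[(3S)-7-(benzyloxy)chroman-3-yl]but-3-en-2-one | COc1ccc([C@H]2COc3cc(OCc4ccccc4)ccc3[C@@H]2C(=[N+]=[N-])C(=O)/C=C/[C@H]2COc3cc(OCc4ccccc4)ccc3C2)c(OCc2ccccc2)c1
A9 | alternative 3 | methoxyacetylene | COC#C
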